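The route rests on reading the chain Ar–C7–C8(C9)–C8′(C9′)–C7′–Ar′ of the 2,3-dibenzylbutane-1,4-diol core (ArCH2 = C7, CH = C8, CH2OAc = C9; primes = syringyl half) as the saturated edge of a throw-away cyclohexene ring. One catalytic enantioselective [4+2] cycloaddition forms C7–C8 and C7′–C8′, closes that ring and copies the E geometry of dimethyl fumarate into the trans (8R,8′R) pair, with C9/C9′ as the ester carbons. The precursor is the (1E,3E)-butadiene carrying the veratryl ring at one end and the O-benzylated syringyl ring at the other. The inner diene carbons are later excised by alkene cleavage and double decarboxylation. This makes C7/C7′ CH2, so only the fumarate face matters.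

Key step: step 5

Assumption: the sense of induction in step 5 follows the accepted binding model of N-protonated oxazaborolidines for α,β-unsaturated esters, on which the (R)-diphenylprolinol-derived catalyst leaves the Re,Re face of the fumarate open. Both antipodes of the catalyst precursor are commercial, so the choice can be inverted without changing the route.

Remark: compounds 9–12 are drawn as one of the two possible 3,6-cis orientations. The other orientation of the diene differs only at C7/C7′, needs no separation and converges at 13.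

Step 1
Reactants: 1 syringaldehyde (4-hydroxy-3,5-dimethoxybenzaldehyde)
Product: 2 4-(benzyloxy)-3,5-dimethoxybenzaldehyde
Conditions: BnBr, K2CO3, DMF, 60 °C
Reagents that add atoms: benzyl bromide, BrCc1ccccc1
Why: Williamson ether synthesis on the acidic para-formyl phenol; the benzyl ether tolerates every later reagent and is the only group removed by the neutral final hydrogenolysis.

Step 2
Reactants: 2 4-(benzyloxy)-3,5-dimethoxybenzaldehyde
Product: 3 [4-(benzyloxy)-3,5-dimethoxyphenyl]methanol
Conditions: NaBH4, MeOH–THF, 0 °C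
Reagents that add atoms: none
Why: Sodium borohydride reduction of an aromatic aldehyde to the benzylic alcohol, with no other reducible group present.

Step 3
Reactants: 3 [4-(benzyloxy)-3,5-dimethoxyphenyl]methanol
Product: 5 diethyl [4-(benzyloxy)-3,5-dimethoxybenzyl]phosphonate, via 4-(benzyloxy)-3,5-dimethoxybenzyl chloride 4 (not isolated)
Conditions: SOCl2, CH2Cl2, 0 °C → rt, evaporate; then P(OEt)3 (neat), 130 °C
Reagents that add atoms: thionyl chloride, O=S(Cl)Cl (Cl of 4 only); triethyl phosphite, CCOP(OCC)OCC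
Why: Chlorodehydroxylation of an electron-rich benzylic alcohol followed by a Michaelis–Arbuzov reaction; the labile chloride 4 is only freed of volatiles and heated at once with the phosphite, which avoids storing a reactive benzylic halide.

Step 4
Reactants: 5 diethyl [4-(benzyloxy)-3,5-dimethoxybenzyl]phosphonate; 6 (E)-3,4-dimethoxycinnamaldehyde
Product: 7 (1E,3E)-1-[4-(benzyloxy)-3,5-dimethoxyphenyl]-4-(3,4-dimethoxyphenyl)buta-1,3-diene
Conditions: KOt-Bu, THF, 0 °C → rt
Reagents that add atoms: none
Why: Horner–Wadsworth–Emmons olefination of a benzylic phosphonate anion with a non-enolisable enal is strongly E-selective and leaves the E alkene of 6 untouched, so one olefination fixes both aryl groups on an (E,E)-diene that can be purified by crystallisation.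

Step 5
Reactants: 7 (1E,3E)-1-[4-(benzyloxy)-3,5-dimethoxyphenyl]-4-(3,4-dimethoxyphenyl)buta-1,3-diene; 8 dimethyl fumarate
Product: 9 dimethyl (1R,2R,3R,6S)-3-[4-(benzyloxy)-3,5-dimethoxyphenyl]-6-(3,4-dimethoxyphenyl)cyclohex-4-ene-1,2-dicarboxylate (esters trans, aryl groups cis)
Conditions: (R)-3,3-diphenyl-1-(o-tolyl)tetrahydro-1H,3H-pyrrolo[1,2-c][1,3,2]oxazaborole (20 mol %), Tf2NH (18 mol %), 8 (2 equiv), CH2Cl2, −20 → 4 °C
Reagents that add atoms: none
Why: The N-protonated oxazaborolidine binds one of the two equivalent fumarate carbonyls (s-trans ester, α-C–H···O contact), lowers the LUMO and lets the electron-rich s-cis diene add in a concerted, asynchronous, suprafacial [π4s+π2s] cycloaddition that forms C7–C8 and C7′–C8′. The closest known reaction type is the oxazaborolidinium-catalysed enantioselective Diels–Alder reaction of dialkyl fumarates with 1,3-dienes, and thermal Diels–Alder reactions of (E,E)-1,4-diarylbutadienes show that such dienes reach the reactive s-cis form. The single new ring, the cyclohexene, is closed intermolecularly in the [4+2] mode, both ring σ-bonds arising in the same step. C8 and C8′ (ring C1, C2) are trans because the E geometry of 8 is retained, and R,R because the catalyst aryl group covers the Si,Si face so that the diene adds to the Re,Re face. C7 and C7′ (ring C6, C3) are cis to each other because both aryl groups are outside substituents of the E,E-diene, and which ester lies endo is left open since both centres become CH2 in step 8. The step therefore needs only face selectivity on 8 and retention of its geometry: the C2h symmetry of 8 makes both binding sites and both diene orientations equivalent for C8/C8′, no regiochemistry arises, and keeping Tf2NH below the oxazaborolidine loading leaves no free acid to attack the diene.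

Step 6
Reactants: 9 dimethyl (1R,2R,3R,6S)-3-[4-(benzyloxy)-3,5-dimethoxyphenyl]-6-(3,4-dimethoxyphenyl)cyclohex-4-ene-1,2-dicarboxylate
Product: 11 dimethyl (2R,3R)-2-{(1R)-1-[4-(benzyloxy)-3,5-dimethoxyphenyl]-2-oxoethyl}-3-[(1S)-1-(3,4-dimethoxyphenyl)-2-oxoethyl]butanedioate, via dimethyl (1R,2R,3R,4R,5S,6S)-3-[4-(benzyloxy)-3,5-dimethoxyphenyl]-6-(3,4-dimethoxyphenyl)-4,5-dihydroxycyclohexane-1,2-dicarboxylate 10 (not isolated)
Conditions: OsO4 (4 mol %), NaIO4 (4 equiv), 2,6-lutidine, 1,4-dioxane–H2O, rt; used crude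
Reagents that add atoms: osmium tetroxide, O=[Os](=O)(=O)=O (transfers both O atoms, regenerated in situ); sodium periodate, [Na+].[O-]I(=O)(=O)=O (terminal O source)
Why: Lemieux–Johnson oxidation, in which osmium tetroxide adds suprafacially to the only alkene from the face anti to the two cis aryl groups and periodate cleaves cis-diol 10 as it forms, conditions that spare the electron-rich arenes (which ozone or RuO4 could attack) and the C8/C8′ centres, while the two transient carbinol centres vanish in the same flask.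

Step 7
Reactants: 11 dimethyl (2R,3R)-2-{(1R)-1-[4-(benzyloxy)-3,5-dimethoxyphenyl]-2-oxoethyl}-3-[(1S)-1-(3,4-dimethoxyphenyl)-2-oxoethyl]butanedioate
Product: 12 (2R,3S,4S,5S)-2-[4-(benzyloxy)-3,5-dimethoxyphenyl]-5-(3,4-dimethoxyphenyl)-3,4-bis(methoxycarbonyl)hexanedioic acid (C8/C8′ spatially unchanged; their descriptors change only through substituent priority)
Conditions: NaClO2, NaH2PO4, 2-methyl-2-butene (large excess), t-BuOH–THF–H2O, 0 °C → rt
Reagents that add atoms: sodium chlorite, [Na+].[O-]Cl=O
Why: Pinnick oxidation converts both aldehydes into acids at buffered pH that does not enolise the esters, and the excess alkene traps hypochlorous acid before it can chlorinate the arenes.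

Step 8
Reactants: 12 (2R,3S,4S,5S)-2-[4-(benzyloxy)-3,5-dimethoxyphenyl]-5-(3,4-dimethoxyphenyl)-3,4-bis(methoxycarbonyl)hexanedioic acid
Product: 13 dimethyl (2R,3R)-2-[4-(benzyloxy)-3,5-dimethoxybenzyl]-3-(3,4-dimethoxybenzyl)butanedioate
Conditions: 9-mesityl-10-phenylacridinium BF4 (5 mol %), (PhS)2 (20 mol %), i-Pr2NEt (40 mol %), CF3CH2OH–EtOAc, 450 nm LEDs, N2, rt
Reagents that add atoms: none
Why: Photoredox hydrodecarboxylation of arylacetic acids, in which single-electron oxidation of each arylacetate by the excited acridinium triggers loss of CO2 to a stabilised benzylic radical that takes hydrogen from thiophenol formed in situ, so C7/C7′ become CH2 and all adduct diastereomers converge, while C8/C8′ are never radical or enolate sites and keep their configuration.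

Step 9
Reactants: 13 dimethyl (2R,3R)-2-[4-(benzyloxy)-3,5-dimethoxybenzyl]-3-(3,4-dimethoxybenzyl)butanedioate
Product: 14 (2R,3R)-2-[4-(benzyloxy)-3,5-dimethoxybenzyl]-3-(3,4-dimethoxybenzyl)butane-1,4-diol
Conditions: LiAlH4, THF, 0 °C → rt
Reagents that add atoms: none
Why: Lithium aluminium hydride reduction of both esters to primary alcohols, hydride addition at 0 °C outrunning enolisation so that C8/C8′ are not epimerised and are configurationally fixed thereafter.

Step 10
Reactants: 14 (2R,3R)-2-[4-(benzyloxy)-3,5-dimethoxybenzyl]-3-(3,4-dimethoxybenzyl)butane-1,4-diol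
Product: 15 (2R,3R)-2-[4-(benzyloxy)-3,5-dimethoxybenzyl]-3-(3,4-dimethoxybenzyl)butane-1,4-diyl diacetate
Conditions: Ac2O, pyridine, DMAP (cat.), CH2Cl2, rt
Reagents that add atoms: acetic anhydride, CC(=O)OC(C)=O
Why: DMAP-catalysed acylation of two unhindered primary alcohols, with the phenol still masked so that only C9–O and C9′–O are acetylated.

Step 11
Reactants: 15 (2R,3R)-2-[4-(benzyloxy)-3,5-dimethoxybenzyl]-3-(3,4-dimethoxybenzyl)butane-1,4-diyl diacetate
Product: 16 Justin C, (2R,3R)-2-(3,4-dimethoxybenzyl)-3-(4-hydroxy-3,5-dimethoxybenzyl)butane-1,4-diyl diacetate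
Conditions: H2 (1 atm), 10 % Pd/C, EtOAc–EtOH, rt
Reagents that add atoms: none
Why: Catalytic hydrogenolysis cleaves only the benzyl aryl ether under neutral conditions, leaving acetates, methyl ethers and the oxygen-free benzylic C7/C7′ positions untouched.

Compound list
1 | syringaldehyde | COc1cc(C=O)cc(OC)c1O | starting material
2 | 4-(benzyloxy)-3,5-dimethoxybenzaldehyde | COc1cc(C=O)cc(OC)c1OCc1ccccc1 | intermediate
3 | [4-(benzyloxy)-3,5-dimethoxyphenyl]methanol | COc1cc(CO)cc(OC)c1OCc1ccccc1 | intermediate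
4 | 4-(benzyloxy)-3,5-dimethoxybenzyl chloride | COc1cc(CCl)cc(OC)c1OCc1ccccc1 | intermediate (not isolated)
5 | diethyl [4-(benzyloxy)-3,5-dimethoxybenzyl]phosphonate | CCOP(=O)(Cc1cc(OC)c(OCc2ccccc2)c(OC)c1)OCC | intermediate
6 | (E)-3,4-dimethoxycinnamaldehyde | COc1ccc(/C=C/C=O)cc1OC | starting material
7 | (1E,3E)-1-[4-(benzyloxy)-3,5-dimethoxyphenyl]-4-(3,4-dimethoxyphenyl)buta-1,3-diene | COc1ccc(/C=C/C=C/c2cc(OC)c(OCc3ccccc3)c(OC)c2)cc1OC | intermediate
8 | dimethyl fumarate | COC(=O)/C=C/C(=O)OC | starting material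
9 | dimethyl (1R,2R,3R,6S)-3-[4-(benzyloxy)-3,5-dimethoxyphenyl]-6-(3,4-dimethoxyphenyl)cyclohex-4-ene-1,2-dicarboxylate | COc1ccc([C@@H]2[C@@H](C(=O)OC)[C@H](C(=O)OC)[C@H](c3cc(OC)c(OCc4ccccc4)c(OC)c3)C=C2)cc1OC | intermediate
10 | dimethyl (1R,2R,3R,4R,5S,6S)-3-[4-(benzyloxy)-3,5-dimethoxyphenyl]-6-(3,4-dimethoxyphenyl)-4,5-dihydroxycyclohexane-1,2-dicarboxylate | COc1ccc([C@@H]2[C@@H](C(=O)OC)[C@H](C(=O)OC)[C@H](c3cc(OC)c(OCc4ccccc4)c(OC)c3)[C@@H](O)[C@H]2O)cc1OC | intermediate (not isolated)
11 | dimethyl (2R,3R)-2-{(1R)-1-[4-(benzyloxy)-3,5-dimethoxyphenyl]-2-oxoethyl}-3-[(1S)-1-(3,4-dimethoxyphenyl)-2-oxoethyl]butanedioate | COc1ccc([C@@H](C=O)[C@@H](C(=O)OC)[C@H](C(=O)OC)[C@H](c2cc(OC)c(OCc3ccccc3)c(OC)c2)C=O)cc1OC | intermediate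
12 | (2R,3S,4S,5S)-2-[4-(benzyloxy)-3,5-dimethoxyphenyl]-5-(3,4-dimethoxyphenyl)-3,4-bis(methoxycarbonyl)hexanedioic acid | COc1ccc([C@@H](C(O)=O)[C@@H](C(=O)OC)[C@H](C(=O)OC)[C@H](c2cc(OC)c(OCc3ccccc3)c(OC)c2)C(O)=O)cc1OC | intermediate
13 | dimethyl (2R,3R)-2-[4-(benzyloxy)-3,5-dimethoxybenzyl]-3-(3,4-dimethoxybenzyl)butanedioate | COc1ccc(C[C@@H](C(=O)OC)[C@H](C(=O)OC)Cc2cc(OC)c(OCc3ccccc3)c(OC)c2)cc1OC | intermediate
14 | (2R,3R)-2-[4-(benzyloxy)-3,5-dimethoxybenzyl]-3-(3,4-dimethoxybenzyl)butane-1,4-diol | COc1ccc(C[C@@H](CO)[C@H](CO)Cc2cc(OC)c(OCc3ccccc3)c(OC)c2)cc1OC | intermediate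
15 | (2R,3R)-2-[4-(benzyloxy)-3,5-dimethoxybenzyl]-3-(3,4-dimethoxybenzyl)butane-1,4-diyl diacetate | COc1ccc(C[C@@H](COC(C)=O)[C@H](COC(C)=O)Cc2cc(OC)c(OCc3ccccc3)c(OC)c2)cc1OC | intermediate
16 | Justin C | COc1ccc(C[C@@H](COC(C)=O)[C@H](COC(C)=O)Cc2cc(OC)c(O)c(OC)c2)cc1OC | target

Total step count: 11. Longest linear sequence: 11 steps (1 → 16; 6 and 8 are purchased).

Steps most likely to fail

Step 5. The doubly end-substituted diene may add too slowly. The strongly acidic catalyst may start cationic oligomerisation of the electron-rich diene or be held back by its five ether oxygens. Facial selectivity may be poor, or a stepwise zwitterionic pathway may erode the trans relation. The fallback replaces catalyst control by auxiliary control; it sets out from 7 and returns at 14.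
- Fumaryl chloride is esterified with (+)-menthol (Et3N, DMAP, CH2Cl2) to di-(+)-menthyl fumarate F1.
- Diene 7 and F1 are combined with Et2AlCl (toluene–CH2Cl2, −40 → 0 °C). Both menthyl groups of the aluminium-bound s-trans diester shield the Si,Si face together, and the alkylaluminium scavenges protic acid. This should give the dimenthyl (1R,2R)-cyclohexene adduct F2, whose diastereomeric purity can be raised by crystallisation.
- F2 is carried through the same chemistry as the main line. OsO4/NaIO4 via the transient cis-diol F3 gives the dialdehyde F4, chlorite oxidation gives the diacid F5, and photoredox hydrodecarboxylation gives the dimenthyl (2R,3R)-dibenzylsuccinate F6.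
- LiAlH4 then reduces F6 to 14 with recovery of the auxiliary.

Step 8. The very electron-rich benzylic radicals may be oxidised further to cations, which then close onto the other arene or are captured by solvent. The second decarboxylation may stall, or the benzyl ether may be lost oxidatively. The fallback generates the same radicals under net reducing conditions; it sets out from 12 and returns at 13. The diacid is coupled with N-hydroxyphthalimide (DIC, DMAP, CH2Cl2) to the bis(N-acyloxyphthalimide) F7. This is submitted to a Barton-type reductive decarboxylation of redox-active esters (NiCl2·6H2O, bathophenanthroline, Zn, PhSiH3, THF–DMF–i-PrOH, 40 °C).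

Step 6. Osmylation of the ring alkene flanked by two aryl-bearing carbons may be slow. The intermediate diol may lactonise onto the cis ester and so escape glycol cleavage. The labile α-aryl dialdehyde may also undergo aldol self-condensation. The fallback avoids the osmate and the free cis-diol; it sets out from 9 and returns at 11. Epoxidation with mCPBA (NaHCO3, CH2Cl2, 0 °C → rt), from either face since the centres are lost, gives the epoxide F8. Periodic acid (H5IO6, THF–H2O, 0 °C → rt) opens and cleaves it in one operation.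

Further compounds
F1 | step 5 | di-(+)-menthyl fumarate, bis[(1S,2R,5S)-2-isopropyl-5-methylcyclohexyl] (E)-but-2-enedioate | CC(C)[C@H]1CC[C@H](C)C[C@@H]1OC(=O)/C=C/C(=O)O[C@H]1C[C@@H](C)CC[C@@H]1C(C)C
F2 | step 5 | di-(+)-menthyl (1R,2R,3R,6S)-3-[4-(benzyloxy)-3,5-dimethoxyphenyl]-6-(3,4-dimethoxyphenyl)cyclohex-4-ene-1,2-dicarboxylate | COc1ccc([C@@H]2[C@@H](C(=O)O[C@H]3C[C@@H](C)CC[C@@H]3C(C)C)[C@H](C(=O)O[C@H]3C[C@@H](C)CC[C@@H]3C(C)C)[C@H](c3cc(OC)c(OCc4ccccc4)c(OC)c3)C=C2)cc1OC
F3 | step 5 | di-(+)-menthyl analogue of cis-diol 10 (both OH anti to the aryl groups) | COc1ccc([C@@H]2[C@@H](C(=O)O[C@H]3C[C@@H](C)CC[C@@H]3C(C)C)[C@H](C(=O)O[C@H]3C[C@@H](C)CC[C@@H]3C(C)C)[C@H](c3cc(OC)c(OCc4ccccc4)c(OC)c3)[C@@H](O)[C@H]2O)cc1OC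
F4 | step 5 | di-(+)-menthyl analogue of dialdehyde 11 | COc1ccc([C@@H](C=O)[C@@H](C(=O)O[C@H]2C[C@@H](C)CC[C@@H]2C(C)C)[C@H](C(=O)O[C@H]2C[C@@H](C)CC[C@@H]2C(C)C)[C@H](c2cc(OC)c(OCc3ccccc3)c(OC)c2)C=O)cc1OC
F5 | step 5 | di-(+)-menthyl analogue of diacid 12 | COc1ccc([C@@H](C(O)=O)[C@@H](C(=O)O[C@H]2C[C@@H](C)CC[C@@H]2C(C)C)[C@H](C(=O)O[C@H]2C[C@@H](C)CC[C@@H]2C(C)C)[C@H](c2cc(OC)c(OCc3ccccc3)c(OC)c2)C(O)=O)cc1OC
F6 | step 5 | di-(+)-menthyl (2R,3R)-2-[4-(benzyloxy)-3,5-dimethoxybenzyl]-3-(3,4-dimethoxybenzyl)butanedioate | COc1ccc(C[C@@H](C(=O)O[C@H]2C[C@@H](C)CC[C@@H]2C(C)C)[C@H](C(=O)O[C@H]2C[C@@H](C)CC[C@@H]2C(C)C)Cc2cc(OC)c(OCc3ccccc3)c(OC)c2)cc1OC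
F7 | step 8 | bis(1,3-dioxoisoindolin-2-yl) ester of diacid 12 | COc1ccc([C@@H](C(=O)ON2C(=O)c3ccccc3C2=O)[C@@H](C(=O)OC)[C@H](C(=O)OC)[C@H](c2cc(OC)c(OCc3ccccc3)c(OC)c2)C(=O)ON2C(=O)c3ccccc3C2=O)cc1OC
F8 | step 6 | 4,5-epoxide of 9 (oxirane drawn anti to the aryl groups) | COc1ccc([C@@H]2[C@@H](C(=O)OC)[C@H](C(=O)OC)[C@H](c3cc(OC)c(OCc4ccccc4)c(OC)c3)[C@H]5O[C@@H]25)cc1OC
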